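**Retrosynthetic overview**

1. Target 23 ⇐ penta-O-benzyl bis-flavanone 22 ⇐ bis(flavan-4-ol) 21 ⇐ bis(4-silyloxyflavan) 20. Desilylation, oxidation at both C4 and debenzylation come last, so no enolisable flavanone meets base or palladium.
2. Key disconnection: the two aryl ether bonds O1–C8a. In each flavanone O1 joins the stereogenic benzylic C2 to C8a of ring A. In unit 2 (the flavanone whose C6 carries the diaryl ether oxygen; unit 1 carries that oxygen at C4′ of its ring B) C8a is para to C6, so a bromine para to the ether oxygen marks the closure site. 20 ⇐ bis(bromoaryl) bis-(S)-carbinol 19.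
3. 19 ⇐ bis(β-silyloxy ketone) 18 by twofold CBS reduction (sets both C2). 18 ⇐ two aldol additions: enolate of keto aldehyde 11 (aldehyde masked) + aldehyde 3, then enolate of 16 + the ring A aldehyde of unit 2.
4. 11 ⇐ SNAr of phenol 8 with 4-fluoroacetophenone 9, then formylation next to bromine. 8 comes from 2,6-dihydroxybenzaldehyde 4, and 3 from 5-bromoresorcinol 1.
5. Ring order: rings A and B of both units enter as arenes; the two pyran rings (ring C of unit 1 and of unit 2) form last and together in step 13.

Key step: step 13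

Remark: C4 of both units ends as a ketone, so the aldol additions are run without stereocontrol. Compounds 13–15 are racemic, 17 and 18 are diastereomer mixtures, and 19–21 are mixtures of epimers at the C4 carbons with both C2 centres (S). In twofold steps the half-converted species are not counted as separate compounds.

**Route**

Step 1
Reactants: 1 5-bromobenzene-1,3-diol
Product: 2 1,3-bis(benzyloxy)-5-bromobenzene
Conditions: BnBr, K2CO3, DMF, 60 °C
Reagents that add atoms: benzyl bromide, BrCc1ccccc1
Why: Williamson etherification of both phenols; the aryl bromide is inert to carbonate.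

Step 2
Reactants: 2 1,3-bis(benzyloxy)-5-bromobenzene
Product: 3 2,4-bis(benzyloxy)-6-bromobenzaldehyde
Conditions: POCl3, DMF, 0 to 80 °C; then H2O, 50 °C
Reagents that add atoms: N,N-dimethylformamide, CN(C)C=O; water, O
Why: Vilsmeier–Haack formylation should enter mainly para to one benzyloxy group and ortho to the other, next to bromine, because the position between the two ethers is more crowded; a minor regioisomer is removed by crystallisation.

Step 3
Reactants: 4 2,6-dihydroxybenzaldehyde
Product: 5 2,6-bis(benzyloxy)benzaldehyde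
Conditions: BnBr, K2CO3, DMF, 70 °C
Reagents that add atoms: benzyl bromide, BrCc1ccccc1
Why: Williamson etherification; warming overcomes the hydrogen bonds of the two hydroxyls to the formyl group.

Step 4
Reactants: 5 2,6-bis(benzyloxy)benzaldehyde
Product: 7 2,6-bis(benzyloxy)phenol, via aryl formate 6 (not isolated)
Conditions: mCPBA, CH2Cl2, 0 °C to rt; aq. NaHCO3 wash; then Et3N, MeOH, rt
Reagents that add atoms: 3-chloroperbenzoic acid, OOC(=O)c1cccc(Cl)c1
Why: Baeyer–Villiger (Dakin-type) oxidation: the electron-rich aryl group migrates to oxygen to give the aryl formate, which amine-catalysed methanolysis cleaves to the phenol without touching the benzyl ethers.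

Step 5
Reactants: 7 2,6-bis(benzyloxy)phenol
Product: 8 2,6-bis(benzyloxy)-4-bromophenol
Conditions: NBS, NaH (cat.), CHCl3, −45 °C to rt
Reagents that add atoms: N-bromosuccinimide, O=C1CCC(=O)N1Br
Why: Electrophilic aromatic bromination: under base catalysis the phenoxide directs NBS to its only open conjugated position, para to oxygen (both ortho positions carry benzyloxy groups), as is known for 2,6-dimethoxyphenol.

Step 6
Reactants: 8 2,6-bis(benzyloxy)-4-bromophenol; 9 4-fluoroacetophenone
Product: 10 1-{4-[2,6-bis(benzyloxy)-4-bromophenoxy]phenyl}ethan-1-one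
Conditions: K2CO3, DMF, 120 °C
Reagents that add atoms: none
Why: Nucleophilic aromatic substitution (SNAr): the para-acetyl group activates fluoride displacement by the hindered phenoxide, while the aryl bromide of 8 is not activated and stays.

Step 7
Reactants: 10 1-{4-[2,6-bis(benzyloxy)-4-bromophenoxy]phenyl}ethan-1-one
Product: 11 3-(4-acetylphenoxy)-2,4-bis(benzyloxy)-6-bromobenzaldehyde
Conditions: Cl2CHOMe, SnCl4, CH2Cl2, −20 to 0 °C; ice–water
Reagents that add atoms: dichloromethyl methyl ether, COC(Cl)Cl; water, O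
Why: Rieche formylation: the brominated ring is the only strongly activated arene (attack ortho and para to benzyloxy groups) and its two open positions are equivalent, so the formyl group must enter next to bromine, while the acetyl-bearing ring is deactivated.

Step 8
Reactants: 11 3-(4-acetylphenoxy)-2,4-bis(benzyloxy)-6-bromobenzaldehyde; 3 2,4-bis(benzyloxy)-6-bromobenzaldehyde
Product: 14 racemic aldol aldehyde of unit 1, via tert-butyl aldimine 12 (not isolated), via aldol aldimine 13 (not isolated)
Conditions: t-BuNH2, 4 Å MS, CH2Cl2, rt, evaporate; LDA, THF, −78 °C, then 3, −78 °C, AcOH; 10 % aq. citric acid, THF, rt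
Reagents that add atoms: water, O
Why: Chemoselective condensation with tert-butylamine masks the aldehyde as a non-enolisable aldimine (the aryl methyl ketone does not condense), a directed lithium-enolate aldol addition to 3 then builds C3–C4 of unit 1, and mild aqueous acid returns the aldehyde; the new carbinol centre is formed without control because it is oxidised in step 15.

Step 9
Reactants: 14 racemic aldol aldehyde of unit 1
Product: 15 silyl ether of 14
Conditions: TBSOTf, 2,6-lutidine, CH2Cl2, −78 to 0 °C
Reagents that add atoms: tert-butyldimethylsilyl trifluoromethanesulfonate, CC(C)(C)[Si](C)(C)OS(=O)(=O)C(F)(F)F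
Why: Silylation of the hindered benzylic aldol hydroxyl with a silyl triflate blocks retro-aldol and dehydration and caps the C4 oxygen of unit 1 for the key step.

Step 10
Reactants: 15 silyl ether of 14; 16 4-benzyloxyacetophenone
Product: 17 mono-silylated bis-ketone with free aldol hydroxyl on unit 2
Conditions: 16, LDA, THF, −78 °C; then 15, −78 °C; AcOH quench at −78 °C
Reagents that add atoms: none
Why: Directed aldol addition: the preformed lithium enolate of 16 should add to the aldehyde at −78 °C far faster than it exchanges a proton with, or adds to, the β-silyloxy ketone; the new C4 centre of unit 2 is uncontrolled and later oxidised.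

Step 11
Reactants: 17 mono-silylated bis-ketone
Product: 18 bis(β-silyloxy ketone)
Conditions: TBSOTf, 2,6-lutidine, CH2Cl2, −78 to 0 °C
Reagents that add atoms: tert-butyldimethylsilyl trifluoromethanesulfonate, CC(C)(C)[Si](C)(C)OS(=O)(=O)C(F)(F)F
Why: Silyl triflate silylation of the second aldol hydroxyl, as in step 9, so that only the two C2 oxygens are free after reduction.

Step 12
Reactants: 18 bis(β-silyloxy ketone)
Product: 19 bis(bromoaryl) bis-(S)-carbinol
Conditions: (R)-Me-CBS oxazaborolidine (0.4 equiv), BH3·SMe2, THF, −20 °C; MeOH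
Reagents that add atoms: none
Why: Corey–Bakshi–Shibata reduction: with the (R)-oxazaborolidine the aryl group acts as the large substituent and hydride is delivered to the face that gives the (S)-alcohol at both aryl ketones under catalyst control, whatever the configuration at the silyloxy carbons.

Step 13
Reactants: 19 bis(bromoaryl) bis-(S)-carbinol
Product: 20 penta-O-benzyl bis(4-silyloxyflavan)
Conditions: Pd(OAc)2 (10 mol %), 2-(di-tert-butylphosphino)-1,1′-binaphthyl (15 mol %), Cs2CO3, toluene, 80 °C
Reagents that add atoms: none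
Why: Pd(OAc)2 is reduced in the flask to a zerovalent palladium–phosphine species that inserts into each C8a–Br bond; Cs2CO3 then turns the neighbouring (S)-carbinol into an alkoxide on divalent palladium, and C–O reductive elimination from the seven-membered oxapalladacycle forms O1–C8a. The closest known reaction type is the Buchwald-type palladium-catalysed intramolecular O-arylation of secondary alcohols with aryl bromides, which gives chromans. Each pyran ring closes by attack of the C2 oxygen on the bromine-bearing ring A carbon (six-membered ring through a seven-membered metallacycle), once in unit 1 and once in unit 2. No stereocentre is created: the C2–O bonds are never broken, so the (S) configurations from step 12 are carried over unchanged. The step needs reductive elimination to outrun β-hydride elimination of the benzylic alkoxide, which the bulky di-tert-butylbiaryl ligand should secure. Site selectivity is fixed by the position of each bromine and by the silyl cap on the C4 oxygen, which also removes any enolisable ketone.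

Step 14
Reactants: 20 penta-O-benzyl bis(4-silyloxyflavan)
Product: 21 penta-O-benzyl bis(flavan-4-ol)
Conditions: TBAF, THF, rt to 40 °C
Reagents that add atoms: none
Why: Fluoride-mediated desilylation; without a carbonyl group the flavan C2 centres cannot open by retro-oxa-Michael reaction under the basic fluoride.

Step 15
Reactants: 21 penta-O-benzyl bis(flavan-4-ol)
Product: 22 penta-O-benzyl bis-flavanone
Conditions: Dess–Martin periodinane, CH2Cl2, 0 °C to rt
Reagents that add atoms: none
Why: Dess–Martin oxidation of both benzylic alcohols removes the mixed C4 centres and gives the flavanones without base that could open the pyranone ring and racemise C2; all phenols are still benzylated.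

Step 16
Reactants: 22 penta-O-benzyl bis-flavanone
Product: 23 CNP0184214.1
Conditions: H2 (1 atm), Pd/C, EtOAc–MeOH, rt
Reagents that add atoms: none
Why: Hydrogenolysis of the five benzyl aryl ethers over palladium under neutral conditions; the reaction is stopped at full debenzylation so that the benzylic C2–O1 bonds and the ketones remain.

**Compound list**

1 | 5-bromobenzene-1,3-diol | Oc1cc(O)cc(Br)c1 | starting material
2 | 1,3-bis(benzyloxy)-5-bromobenzene | Brc1cc(OCc2ccccc2)cc(OCc2ccccc2)c1 | intermediate
3 | 2,4-bis(benzyloxy)-6-bromobenzaldehyde | O=Cc1c(Br)cc(OCc2ccccc2)cc1OCc1ccccc1 | intermediate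
4 | 2,6-dihydroxybenzaldehyde | O=Cc1c(O)cccc1O | starting material
5 | 2,6-bis(benzyloxy)benzaldehyde | O=Cc1c(OCc2ccccc2)cccc1OCc1ccccc1 | intermediate
6 | 2,6-bis(benzyloxy)phenyl formate | O=COc1c(OCc2ccccc2)cccc1OCc1ccccc1 | intermediate
7 | 2,6-bis(benzyloxy)phenol | Oc1c(OCc2ccccc2)cccc1OCc1ccccc1 | intermediate
8 | 2,6-bis(benzyloxy)-4-bromophenol | Oc1c(OCc2ccccc2)cc(Br)cc1OCc1ccccc1 | intermediate
9 | 4-fluoroacetophenone | CC(=O)c1ccc(F)cc1 | starting material
10 | 1-{4-[2,6-bis(benzyloxy)-4-bromophenoxy]phenyl}ethan-1-one | CC(=O)c1ccc(Oc2c(OCc3ccccc3)cc(Br)cc2OCc2ccccc2)cc1 | intermediate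
11 | 3-(4-acetylphenoxy)-2,4-bis(benzyloxy)-6-bromobenzaldehyde | CC(=O)c1ccc(Oc2c(OCc3ccccc3)cc(Br)c(C=O)c2OCc2ccccc2)cc1 | intermediate
12 | N-tert-butyl aldimine of 11 | CC(=O)c1ccc(Oc2c(OCc3ccccc3)cc(Br)c(C=NC(C)(C)C)c2OCc2ccccc2)cc1 | intermediate
13 | aldol adduct of 12 with 3, aldimine intact (racemic) | OC(c1c(Br)cc(OCc2ccccc2)cc1OCc1ccccc1)CC(=O)c1ccc(Oc2c(OCc3ccccc3)cc(Br)c(C=NC(C)(C)C)c2OCc2ccccc2)cc1 | intermediate
14 | 3-{4-[3-(2,4-bis(benzyloxy)-6-bromophenyl)-3-hydroxypropanoyl]phenoxy}-2,4-bis(benzyloxy)-6-bromobenzaldehyde (racemic) | OC(c1c(Br)cc(OCc2ccccc2)cc1OCc1ccccc1)CC(=O)c1ccc(Oc2c(OCc3ccccc3)cc(Br)c(C=O)c2OCc2ccccc2)cc1 | intermediate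
15 | tert-butyldimethylsilyl ether of 14 (racemic) | CC(C)(C)[Si](C)(C)OC(c1c(Br)cc(OCc2ccccc2)cc1OCc1ccccc1)CC(=O)c1ccc(Oc2c(OCc3ccccc3)cc(Br)c(C=O)c2OCc2ccccc2)cc1 | intermediate
16 | 4-benzyloxyacetophenone | CC(=O)c1ccc(OCc2ccccc2)cc1 | starting material
17 | aldol adduct of 15 with 16: bis-ketone, unit 1 carbinol silylated, unit 2 carbinol free (diastereomer mixture) | CC(C)(C)[Si](C)(C)OC(c1c(Br)cc(OCc2ccccc2)cc1OCc1ccccc1)CC(=O)c1ccc(Oc2c(OCc3ccccc3)cc(Br)c(c2OCc2ccccc2)C(O)CC(=O)c2ccc(OCc3ccccc3)cc2)cc1 | intermediate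
18 | bis(β-silyloxy ketone) (diastereomer mixture) | CC(C)(C)[Si](C)(C)OC(c1c(Br)cc(OCc2ccccc2)cc1OCc1ccccc1)CC(=O)c1ccc(Oc2c(OCc3ccccc3)cc(Br)c(c2OCc2ccccc2)C(O[Si](C)(C)C(C)(C)C)CC(=O)c2ccc(OCc3ccccc3)cc2)cc1 | intermediate
19 | bis(bromoaryl) bis-carbinol, (S) at both free carbinol carbons, silyloxy carbons as epimer mixture | CC(C)(C)[Si](C)(C)OC(c1c(Br)cc(OCc2ccccc2)cc1OCc1ccccc1)C[C@H](O)c1ccc(Oc2c(OCc3ccccc3)cc(Br)c(c2OCc2ccccc2)C(O[Si](C)(C)C(C)(C)C)C[C@H](O)c2ccc(OCc3ccccc3)cc2)cc1 | intermediate
20 | penta-O-benzyl bis(4-silyloxyflavan), (2S) in both units, C4 epimers mixed | CC(C)(C)[Si](C)(C)OC1C[C@@H](c2ccc(Oc3c(OCc4ccccc4)cc4c(c3OCc3ccccc3)C(O[Si](C)(C)C(C)(C)C)C[C@@H](c3ccc(OCc5ccccc5)cc3)O4)cc2)Oc2cc(OCc3ccccc3)cc(OCc3ccccc3)c21 | intermediate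
21 | penta-O-benzyl bis(flavan-4-ol), (2S) in both units, C4 epimers mixed | OC1C[C@@H](c2ccc(Oc3c(OCc4ccccc4)cc4c(c3OCc3ccccc3)C(O)C[C@@H](c3ccc(OCc5ccccc5)cc3)O4)cc2)Oc2cc(OCc3ccccc3)cc(OCc3ccccc3)c21 | intermediate
22 | penta-O-benzyl bis-flavanone, (2S) in both units | O=C1C[C@@H](c2ccc(Oc3c(OCc4ccccc4)cc4c(c3OCc3ccccc3)C(=O)C[C@@H](c3ccc(OCc5ccccc5)cc3)O4)cc2)Oc2cc(OCc3ccccc3)cc(OCc3ccccc3)c21 | intermediate
23 | CNP0184214.1, (2S) in both flavanone units | O=C1C[C@@H](c2ccc(Oc3c(O)cc4c(c3O)C(=O)C[C@@H](c3ccc(O)cc3)O4)cc2)Oc2cc(O)cc(O)c21 | target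

**Step count**

Total: 16 steps. Longest linear sequence: 14 steps (steps 3–16, from 4 to 23).

**Steps most likely to fail**

Step 13. The palladium alkoxide may undergo β-hydride elimination, which oxidises the carbinol to a ketone and leaves a debrominated arene. The silyl group may also shift from the C4 oxygen to the C2 alkoxide, or the second closure may stall. The fallback forms the O1–C2 bond by substitution with inversion instead. It sets out from 18: reduction with the (S)-oxazaborolidine and BH3·SMe2 should give the bis-(R)-carbinol F1. Miyaura borylation of both aryl bromides (B2pin2, PdCl2(dppf), KOAc, dioxane, 90 °C; the weak base forms no alkoxide) should give the bis(pinacol boronate) F2. Oxidation with NaBO3 in THF–water should give the bis-phenol F3. Twofold Mitsunobu cyclisation (PPh3, DIAD, THF, 0 °C) should then close both pyran rings with inversion at C2 and return to 20.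

Step 7. The Lewis acid may cleave the benzyl ether that chelates with the new formyl group, or substitution at the crowded position may be too slow for the ketone-bearing substrate to survive. The fallback avoids both the Lewis acid and the ketone and sets out from 8. SNAr with 4-fluorobenzonitrile (K2CO3, DMF, 90 °C) should give 4-[2,6-bis(benzyloxy)-4-bromophenoxy]benzonitrile F4. Vilsmeier–Haack formylation (POCl3, DMF) should give the formyl nitrile F5. Ethylene glycol with TsOH in toluene should give the dioxolane nitrile F6. MeMgBr with catalytic CuBr, followed by buffered hydrolysis of the ketimine, should give the keto acetal F7. Aldol addition of its lithium enolate to 3 should give the aldol acetal F8. PPTS in acetone–water removes the acetal and returns to 14.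

Step 10. The β-silyloxy ketone may transfer a proton to the enolate and lose silanolate, or the hindered aldolate may revert during quench. The fallback replaces the basic enolate by a neutral enol silane and sets out from 15. Ketone 16 is converted with TMSCl, NaI and Et3N in MeCN into the trimethylsilyl enol ether F9. A Mukaiyama aldol addition of F9 to 15 (BF3·OEt2, CH2Cl2, −78 °C) should return to 17.

**Further compounds**

F1 | step 13 | bis(bromoaryl) bis-carbinol, (R) at both free carbinol carbons | CC(C)(C)[Si](C)(C)OC(c1c(Br)cc(OCc2ccccc2)cc1OCc1ccccc1)C[C@@H](O)c1ccc(Oc2c(OCc3ccccc3)cc(Br)c(c2OCc2ccccc2)C(O[Si](C)(C)C(C)(C)C)C[C@@H](O)c2ccc(OCc3ccccc3)cc2)cc1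
F2 | step 13 | bis(pinacol boronate) of F1 | CC(C)(C)[Si](C)(C)OC(c1c(B2OC(C)(C)C(C)(C)O2)cc(OCc2ccccc2)cc1OCc1ccccc1)C[C@@H](O)c1ccc(Oc2c(OCc3ccccc3)cc(B3OC(C)(C)C(C)(C)O3)c(c2OCc2ccccc2)C(O[Si](C)(C)C(C)(C)C)C[C@@H](O)c2ccc(OCc3ccccc3)cc2)cc1
F3 | step 13 | bis-phenol from F2 | CC(C)(C)[Si](C)(C)OC(c1c(O)cc(OCc2ccccc2)cc1OCc1ccccc1)C[C@@H](O)c1ccc(Oc2c(OCc3ccccc3)cc(O)c(c2OCc2ccccc2)C(O[Si](C)(C)C(C)(C)C)C[C@@H](O)c2ccc(OCc3ccccc3)cc2)cc1
F4 | step 7 | 4-[2,6-bis(benzyloxy)-4-bromophenoxy]benzonitrile | N#Cc1ccc(Oc2c(OCc3ccccc3)cc(Br)cc2OCc2ccccc2)cc1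
F5 | step 7 | 4-[2,6-bis(benzyloxy)-4-bromo-3-formylphenoxy]benzonitrile | N#Cc1ccc(Oc2c(OCc3ccccc3)cc(Br)c(C=O)c2OCc2ccccc2)cc1
F6 | step 7 | 4-[2,6-bis(benzyloxy)-4-bromo-3-(1,3-dioxolan-2-yl)phenoxy]benzonitrile | N#Cc1ccc(Oc2c(OCc3ccccc3)cc(Br)c(C3OCCO3)c2OCc2ccccc2)cc1
F7 | step 7 | 1-{4-[2,6-bis(benzyloxy)-4-bromo-3-(1,3-dioxolan-2-yl)phenoxy]phenyl}ethan-1-one | CC(=O)c1ccc(Oc2c(OCc3ccccc3)cc(Br)c(C3OCCO3)c2OCc2ccccc2)cc1
F8 | step 7 | aldol adduct of F7 with 3, dioxolane intact (racemic) | OC(c1c(Br)cc(OCc2ccccc2)cc1OCc1ccccc1)CC(=O)c1ccc(Oc2c(OCc3ccccc3)cc(Br)c(C3OCCO3)c2OCc2ccccc2)cc1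
F9 | step 10 | {[1-(4-(benzyloxy)phenyl)ethenyl]oxy}trimethylsilane | C=C(O[Si](C)(C)C)c1ccc(OCc2ccccc2)cc1
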